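**Assumption:** the target has no stereocentre and no stereogenic double bond, so "single enantiomer" is read as the achiral compound as drawn; no stereocontrol is needed.
**Convention:** compounds whose atoms end up in the target are numbered; MOMCl, NIS and ICl are treated as reagents. Compounds 4 and 13 are taken as catalogue building blocks.

## Retrosynthetic overview

1. Target 15 ⇐ acidic removal of three MOM groups from the protected 3-prenylflavone 14.
2. C3–prenyl bond ⇐ linear-selective Suzuki–Miyaura coupling of 3-iodoflavone 12 with prenyl-Bpin 13 (no Baker–Venkataraman / diketone prenylation).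
3. Key step: the pyranone C ring and the C3–I handle are made together by ICl-induced 6-endo-dig iodocyclization of diaryl ynone 10.
4. Ynone 10 ⇐ A-ring aryllithium 8 (directed ortho-metalation of 7) + B-ring alkynyl Weinreb amide 5 (Sonogashira from iodide 3).
5. Ring order: A and B rings are bought as phenols 6 and 1; the C ring is the only ring formed (step 6).

## Route

Step 1
Reactants: 1 2-methoxybenzene-1,4-diol (methoxyhydroquinone)
Product: 2 2-methoxy-1,4-bis(methoxymethoxy)benzene
Conditions: NaH (2.4 equiv), MOMCl (2.4 equiv), DMF, 0 °C to rt, Ar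
Reagents that add atoms: chloromethyl methyl ether (MOMCl), COCCl
Why: Williamson-type O-alkylation (MOM protection) of both phenoxides; MOM tolerates the later organolithium, ICl and aqueous base and is removed last by mild acid that spares the prenyl group.

Step 2
Reactants: 2 2-methoxy-1,4-bis(methoxymethoxy)benzene
Product: 3 1-iodo-4-methoxy-2,5-bis(methoxymethoxy)benzene
Conditions: NIS (1.05 equiv), MeCN, 0 °C to rt, dark
Reagents that add atoms: N-iodosuccinimide, O=C1CCC(=O)N1I
Why: Electrophilic aromatic iodination goes to the one unhindered position that is para to OMe and ortho to OMOM (the regiochemistry of 1,2,4-trialkoxybenzenes), under acid-free conditions that leave MOM intact.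

Step 3
Reactants: 3 1-iodo-4-methoxy-2,5-bis(methoxymethoxy)benzene; 4 N-methoxy-N-methylprop-2-ynamide
Product: 5 N-methoxy-3-[4-methoxy-2,5-bis(methoxymethoxy)phenyl]-N-methylprop-2-ynamide
Conditions: PdCl2(PPh3)2 (3 mol %), CuI (6 mol %), K2CO3 (2 equiv), THF, 60 °C
Reagents that add atoms: none
Why: Sonogashira coupling under amine-free carbonate conditions, which suit electron-poor propiolic acid derivatives and avoid aza-Michael addition to the ynamide.

Step 4
Reactants: 6 5-methoxybenzene-1,3-diol (5-methoxyresorcinol)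
Product: 7 1-methoxy-3,5-bis(methoxymethoxy)benzene
Conditions: NaH (2.4 equiv), MOMCl (2.4 equiv), DMF, 0 °C to rt
Reagents that add atoms: chloromethyl methyl ether (MOMCl), COCCl
Why: Williamson-type MOM protection, which also installs the two directing groups needed for the next metalation.

Step 5
Reactants: 7 1-methoxy-3,5-bis(methoxymethoxy)benzene; 5 N-methoxy-3-[4-methoxy-2,5-bis(methoxymethoxy)phenyl]-N-methylprop-2-ynamide
Product: 10 1-[4-methoxy-2,6-bis(methoxymethoxy)phenyl]-3-[4-methoxy-2,5-bis(methoxymethoxy)phenyl]prop-2-yn-1-one, via aryllithium 8 (not isolated), via lithium hemiaminal alkoxide 9 (not isolated)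
Conditions: 7 (1.2 equiv), n-BuLi (1.1 equiv), THF, 0 °C, 1 h; then 5 (1.0 equiv), −78 to −20 °C; AcOH (1.2 equiv), −78 °C, then H2O
Reagents that add atoms: none
Why: Directed ortho-metalation at the carbon flanked by both OMOM groups, then Weinreb ketone synthesis in which the chelated tetrahedral adduct 9 blocks over-addition and gives the ynone on protonation.

Step 6
Reactants: 10 1-[4-methoxy-2,6-bis(methoxymethoxy)phenyl]-3-[4-methoxy-2,5-bis(methoxymethoxy)phenyl]prop-2-yn-1-one
Product: 12 3-iodo-7-methoxy-5-(methoxymethoxy)-2-[4-methoxy-2,5-bis(methoxymethoxy)phenyl]-4H-chromen-4-one, via O-methoxymethyl oxonium chloride 11 (not isolated)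
Conditions: ICl (1.1 equiv, 1 M in CH2Cl2), CH2Cl2, −78 °C, 30 min; aq. Na2S2O3/NaHCO3 quench
Reagents that add atoms: iodine monochloride, ClI
Why: ICl-induced 6-endo-dig iodocyclization of an o-alkoxyaryl ynone (Larock type), in which an ortho ether oxygen attacks the iodonium at the B-ring-bearing alkyne carbon and the oxonium 11 loses its MOM group as MOMCl; the two ortho OMOM groups are equivalent, so only one chromone can form.

Step 7
Reactants: 12 3-iodo-7-methoxy-5-(methoxymethoxy)-2-[4-methoxy-2,5-bis(methoxymethoxy)phenyl]-4H-chromen-4-one; 13 4,4,5,5-tetramethyl-2-(3-methylbut-2-en-1-yl)-1,3,2-dioxaborolane (prenyl-Bpin)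
Product: 14 7-methoxy-5-(methoxymethoxy)-2-[4-methoxy-2,5-bis(methoxymethoxy)phenyl]-3-(3-methylbut-2-en-1-yl)-4H-chromen-4-one
Conditions: 13 (1.5 equiv), Pd-PEPPSI-IPent (4 mol %), KOH (5 M aq, 3 equiv), THF, 65 °C, 2 h, Ar
Reagents that add atoms: none
Why: Suzuki–Miyaura sp2–sp3 coupling of the readily oxidatively adding 3-iodoflavone, where the bulky NHC ligand directs reductive elimination from the π-prenyl–Pd intermediate to the unsubstituted terminus and so gives the linear prenyl group.

Step 8
Reactants: 14 7-methoxy-5-(methoxymethoxy)-2-[4-methoxy-2,5-bis(methoxymethoxy)phenyl]-3-(3-methylbut-2-en-1-yl)-4H-chromen-4-one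
Product: 15 artoindonesianin Q, 2-(2,5-dihydroxy-4-methoxyphenyl)-5-hydroxy-7-methoxy-3-(3-methylbut-2-en-1-yl)-4H-chromen-4-one
Conditions: HCl (1.25 M in MeOH), THF, 40 °C, Ar; aq. NaHCO3/Na2S2O4 work-up
Reagents that add atoms: none
Why: Acid-catalysed acetal exchange removes all three MOM groups as dimethoxymethane, and the prenyl olefin survives because 5-OH or 2'-OH could only add to it through 8-membered rings; argon and dithionite protect the free hydroquinone.

## Compound list

1 | 2-methoxybenzene-1,4-diol (methoxyhydroquinone) | COc1cc(O)ccc1O | starting material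
2 | 2-methoxy-1,4-bis(methoxymethoxy)benzene | COCOc1ccc(OCOC)c(OC)c1 | intermediate
3 | 1-iodo-4-methoxy-2,5-bis(methoxymethoxy)benzene | COCOc1cc(OC)c(OCOC)cc1I | intermediate
4 | N-methoxy-N-methylprop-2-ynamide | C#CC(=O)N(C)OC | starting material
5 | N-methoxy-3-[4-methoxy-2,5-bis(methoxymethoxy)phenyl]-N-methylprop-2-ynamide | COCOc1cc(OC)c(OCOC)cc1C#CC(=O)N(C)OC | intermediate
6 | 5-methoxybenzene-1,3-diol (5-methoxyresorcinol) | COc1cc(O)cc(O)c1 | starting material
7 | 1-methoxy-3,5-bis(methoxymethoxy)benzene | COCOc1cc(OC)cc(OCOC)c1 | intermediate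
8 | [4-methoxy-2,6-bis(methoxymethoxy)phenyl]lithium | [Li]c1c(OCOC)cc(OC)cc1OCOC | intermediate (not isolated)
9 | lithium hemiaminal alkoxide from 8 and 5 (racemic, transient) | COCOc1cc(OC)cc(OCOC)c1C(O[Li])(N(C)OC)C#Cc1cc(OCOC)c(OC)cc1OCOC | intermediate (not isolated)
10 | 1-[4-methoxy-2,6-bis(methoxymethoxy)phenyl]-3-[4-methoxy-2,5-bis(methoxymethoxy)phenyl]prop-2-yn-1-one | COCOc1cc(OC)cc(OCOC)c1C(=O)C#Cc1cc(OCOC)c(OC)cc1OCOC | intermediate
11 | 3-iodo-7-methoxy-1-(methoxymethyl)-5-(methoxymethoxy)-2-[4-methoxy-2,5-bis(methoxymethoxy)phenyl]-4-oxo-4H-chromen-1-ium chloride | COC[O+]1C(c2cc(OCOC)c(OC)cc2OCOC)=C(I)C(=O)c2c(OCOC)cc(OC)cc21.[Cl-] | intermediate (not isolated)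
12 | 3-iodo-7-methoxy-5-(methoxymethoxy)-2-[4-methoxy-2,5-bis(methoxymethoxy)phenyl]-4H-chromen-4-one | COCOc1cc(OC)cc2oc(-c3cc(OCOC)c(OC)cc3OCOC)c(I)c(=O)c12 | intermediate
13 | 4,4,5,5-tetramethyl-2-(3-methylbut-2-en-1-yl)-1,3,2-dioxaborolane (prenyl-Bpin) | CC(C)=CCB1OC(C)(C)C(C)(C)O1 | starting material
14 | 7-methoxy-5-(methoxymethoxy)-2-[4-methoxy-2,5-bis(methoxymethoxy)phenyl]-3-(3-methylbut-2-en-1-yl)-4H-chromen-4-one | COCOc1cc(OC)cc2oc(-c3cc(OCOC)c(OC)cc3OCOC)c(CC=C(C)C)c(=O)c12 | intermediate
15 | artoindonesianin Q | COc1cc(O)c2c(=O)c(CC=C(C)C)c(-c3cc(O)c(OC)cc3O)oc2c1 | target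

## Step count

Total steps: 8. Longest linear sequence: 7 (steps 1, 2, 3, 5, 6, 7, 8); step 4 is the one-step A-ring branch.

## Three steps most likely to fail

**Step 6 (ICl iodocyclization).** The risks are competing ring iodination of the two very electron-rich arenes, sluggish loss of MOM from the oxonium, and 5-endo attack by the B-ring 2'-OMOM oxygen to give a benzofuran. The fallback sets out from 10 and returns at 12. Brief treatment of 10 with dilute HCl in MeOH at 0 °C removes one of the two carbonyl-chelated A-ring MOM groups and gives 1-[2-hydroxy-4-methoxy-6-(methoxymethoxy)phenyl]-3-[4-methoxy-2,5-bis(methoxymethoxy)phenyl]prop-2-yn-1-one F1. Catalytic DMAP in DMF then closes the pyranone by 6-endo oxa-Michael addition to give 7-methoxy-5-(methoxymethoxy)-2-[4-methoxy-2,5-bis(methoxymethoxy)phenyl]-4H-chromen-4-one F2. Carbonyl-directed C3 lithiation of F2 with LDA in THF at −78 °C and an iodine quench gives 12. This replaces the electrophilic cyclization by a nucleophilic one and installs iodine by deprotonation instead.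

**Step 7 (Suzuki prenylation).** The risks are branched (reverse-prenyl) product, protodeiodination, and hydroxide attack on the pyranone under the aqueous KOH. The fallback sets out from 12 and returns at 14. Base-free Stille coupling of 12 with allyltributylstannane (Pd(PPh3)4, DMF, 80 °C), which has no regiochemical ambiguity, gives 7-methoxy-5-(methoxymethoxy)-2-[4-methoxy-2,5-bis(methoxymethoxy)phenyl]-3-(prop-2-en-1-yl)-4H-chromen-4-one F3. Olefin cross-metathesis of F3 with excess 2-methyl-2-butene (Grubbs II, CH2Cl2, 40 °C) turns the allyl group into prenyl and gives 14.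

**Step 5 (metalation and Weinreb acylation).** The risks are lithiation between OMOM and OMe instead of between the two OMOM groups, and conjugate addition or N–OMe cleavage when the hindered aryllithium meets the ynamide. The fallback reverses the polarity of the ketone synthesis, sets out from 7 and 3, and returns at 10. Aryllithium 8 is quenched with DMF to give 4-methoxy-2,6-bis(methoxymethoxy)benzaldehyde F4, whose symmetry shows the lithiation regiochemistry at once by NMR. Iodide 3 is coupled with trimethylsilylacetylene (PdCl2(PPh3)2, CuI, Et3N, THF) to give trimethyl{[4-methoxy-2,5-bis(methoxymethoxy)phenyl]ethynyl}silane F5. K2CO3 in MeOH desilylates F5 to 1-ethynyl-4-methoxy-2,5-bis(methoxymethoxy)benzene F6. The lithium acetylide of F6 (n-BuLi, THF, −78 °C) adds to F4 to give racemic 1-[4-methoxy-2,6-bis(methoxymethoxy)phenyl]-3-[4-methoxy-2,5-bis(methoxymethoxy)phenyl]prop-2-yn-1-ol F7. MnO2 in CH2Cl2 oxidizes F7 to 10.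

## Further compounds

F1 | step 6 | 1-[2-hydroxy-4-methoxy-6-(methoxymethoxy)phenyl]-3-[4-methoxy-2,5-bis(methoxymethoxy)phenyl]prop-2-yn-1-one | COCOc1cc(OC)cc(O)c1C(=O)C#Cc1cc(OCOC)c(OC)cc1OCOC
F2 | step 6 | 7-methoxy-5-(methoxymethoxy)-2-[4-methoxy-2,5-bis(methoxymethoxy)phenyl]-4H-chromen-4-one | COCOc1cc(OC)cc2oc(-c3cc(OCOC)c(OC)cc3OCOC)cc(=O)c12
F3 | step 7 | 7-methoxy-5-(methoxymethoxy)-2-[4-methoxy-2,5-bis(methoxymethoxy)phenyl]-3-(prop-2-en-1-yl)-4H-chromen-4-one | COCOc1cc(OC)cc2oc(-c3cc(OCOC)c(OC)cc3OCOC)c(CC=C)c(=O)c12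
F4 | step 5 | 4-methoxy-2,6-bis(methoxymethoxy)benzaldehyde | COCOc1cc(OC)cc(OCOC)c1C=O
F5 | step 5 | trimethyl{[4-methoxy-2,5-bis(methoxymethoxy)phenyl]ethynyl}silane | COCOc1cc(OC)c(OCOC)cc1C#C[Si](C)(C)C
F6 | step 5 | 1-ethynyl-4-methoxy-2,5-bis(methoxymethoxy)benzene | COCOc1cc(OC)c(OCOC)cc1C#C
F7 | step 5 | racemic 1-[4-methoxy-2,6-bis(methoxymethoxy)phenyl]-3-[4-methoxy-2,5-bis(methoxymethoxy)phenyl]prop-2-yn-1-ol | COCOc1cc(OC)cc(OCOC)c1C(O)C#Cc1cc(OCOC)c(OC)cc1OCOC
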